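I have no constants for this flask, just two earlier runs, so I read one working number from them.

| flask | starting material | gas phase | protic impurity | free catalyst | remark | time |
|---|---|---|---|---|---|---|
| autumn | 2 M | 150 mM (held) | 0.56 M | 0.96 mol% | run made earlier |  |
| midnight | 2 M | 150 mM (held) | 0.88 M | 0.96 mol% | run made earlier |  |
| flask | 2.0 M | 150 mM (held) | 0.400 M | 0.96 mol% |  | 12 h |

| run | time / h | product / % | starting material / % |
|---|---|---|---|
| autumn | 0.500 | 6 | 97 |
| autumn | 1.33 | 9 | 88 |
| autumn | 2.50 | 16 | 82 |
| autumn | 4.00 | 23 | 77 |
| autumn | 6.00 | 33 | 63 |
| autumn | 8.00 | 42 | 60 |
| midnight | 1.33 | 10 | 91 |
| midnight | 2.50 | 16 | 83 |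
| midnight | 4.00 | 24 | 79 |
| midnight | 5.00 | 30 | 69 |
| midnight | 6.00 | 34 | 65 |
| midnight | 8.00 | 40 | 57 |

(readings scatter by 1.5 percentage points)

- the numbers in the tables scatter by 1.5 percentage points (one standard deviation)
- at the start none of the gas phase is in solution

- Thursday's: doubling the saturation concentration of gas phase, all else as stated
- Saturday's: doubling the amount of free catalyst, all else as stated
- Sunday's: doubling the transfer coefficient of the gas phase, all else as stated

- how much product there is at 12 h, in percent of the starting material charged
- the change that raises the amount of product at 12 h, in percent of the starting material charged most ("none" if none brings more than 2 percentage points) (Thursday's / Saturday's / Sunday's / none)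
- amount of product at 12 h, in percent of the starting material charged, after Sunday's

At the bench I would draw a straight line from the start through the last reading. Between the runs the protic impurity rises by a factor of 1.57, yet the product at 8.00 h shifts by 2 percentage points, with a scatter of 1.5 points on each reading. So I pool the two at 41.0%. The straight line then gives 61.5% at 12 h.

But I assume the rate follows the starting material left, with the gas phase held: pseudo-first-order. The time in which the unreacted share halves is then 10.5 h. I call it the working half-life.

For these runs I take the ratio of time to working half-life as my mark for the border of the straight line. It is 0.762 at the last reading and 1.14 in the flask. The curve gives 54.7% for the flask, 6.8 points below the line, which is more than the scatter. So the flask stands past the border, and I commit to the curve.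

The forecast says 56%, with a range of 52% to 61%, higher than my figure. It picks Saturday's and puts Sunday's at 57%, with a range of 53% to 64%, reasoning that “Gas uptake is therefore fast, the chemistry limits”.

The flask gives 51.8%. Saturday's adds 27 points, more than Thursday's 20 points. Sunday's ends at 52.0%, a gain of 0.26 points.

    starting material + dissolved gas + free catalyst → free catalyst + product (k = 40.0 /M²/h)
    dissolved gas + free catalyst ⇌ idle complex, settled at all times (K = 2.60 /M)
    starting material + free catalyst → spent catalyst (k = 0.0460 /M/h)
    dissolved gas + protic impurity → quenched reagent (k = 0.750 /M/h)
    gas phase ⇌ dissolved gas, rate k5*(csat - [dissolved gas]) (kL = 56.0 /h)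

The flask is still moving at 12.0 h, with 48% of its starting material left. At 120 h its product reads 96.2% and its starting material 3.08%, while spent catalyst has grown from 42.1% to 77.7% of the catalyst charged. The working half-life gives >99.9% at that time, more than the computed product.

For the neighbour flask read at 5.0 h, the ratio is 0.476 and the working half-life gives 28.1%. The computed product there is 29.7%.

Readings and results are calculated from invented constants; scatter was added.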